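Ring B is not bought but grown around the finished carbinol. Its pattern, carbinol carbon C7 on B4, the phenol oxygen on the neighbouring B5 and the CH2 link to ring A on B1, is what a C7–O–B bridge between two alkynes delivers. The (S)-alkynol, made from geraniol, is esterified onto an ethynylboronate, and ruthenium joins this bridged diyne to the propargyl arene of ring A. One operation forms B4–B5, B2–B3 and B6–B1, closes ring B plus a sacrificial oxaborole, and leaves boron where the phenol belongs. The precursor is a tertiary propargylic alcohol whose alkyne end (B3) carries a removable SiMe3 group that orients the third alkyne.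

Key step: step 12

Remark: ring A is the catechol ring and ring B the phenol ring (B1 carries the CH2, B4 the carbinol carbon C7, B5 the hydroxyl); it is assumed that L-(+)-diethyl tartrate gives the (2S,3S)-epoxide of geraniol, as is established for E-configured allylic alcohols, and because the C7–O bond is never broken afterwards, this one step fixes the enantiomer.

Step 1
Reactants: 1 geraniol
Product: 2 (2S,3S)-2,3-epoxygeraniol
Conditions: Ti(OiPr)4 (5 mol %), L-(+)-diethyl tartrate (7 mol %), t-BuOOH (1.5 equiv, in decane), 4 Å MS, CH2Cl2, −20 °C
Reagents that add atoms: tert-butyl hydroperoxide CC(C)(C)OO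
Why: Sharpless asymmetric epoxidation: the allylic hydroxyl docks on the titanium tartrate complex, so only the C2=C3 alkene is oxidised, and the L-(+)-tartrate ligand dictates the face of oxygen delivery, setting C2 and C3 (the later C7) both as S.

Step 2
Reactants: 2 (2S,3S)-2,3-epoxygeraniol
Product: 3 [(2S,3S)-3-methyl-3-(4-methylpentyl)oxiran-2-yl]methanol
Conditions: H2 (1 atm), Pd/C, EtOAc, rt
Reagents that add atoms: none
Why: Heterogeneous catalytic hydrogenation saturates the only remaining alkene, while the aliphatic epoxide and both stereocentres are left alone under neutral conditions.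

Step 3
Reactants: 3 [(2S,3S)-3-methyl-3-(4-methylpentyl)oxiran-2-yl]methanol
Product: 4 (2S,3R)-3-(chloromethyl)-2-methyl-2-(4-methylpentyl)oxirane
Conditions: PPh3, CCl4, NaHCO3, reflux
Reagents that add atoms: tetrachloromethane ClC(Cl)(Cl)Cl
Why: Appel reaction: chloride displaces the alkoxyphosphonium group by SN2 at the primary carbon under buffered conditions that spare the acid-sensitive epoxide; no bond to a stereocentre is broken, and the CH carbon is now called R only because CH2Cl outranks the ring carbon.

Step 4
Reactants: 4 (2S,3R)-3-(chloromethyl)-2-methyl-2-(4-methylpentyl)oxirane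
Product: 7 (S)-3,7-dimethyl-1-(trimethylsilyl)oct-1-yn-3-ol, via dilithium alkynolate 5 (not isolated), via bis(trimethylsilyl) derivative 6 (not isolated)
Conditions: n-BuLi (3.3 equiv), THF, −78 to −20 °C; Me3SiCl (3 equiv), −78 °C to rt; then 1 M HCl, THF/MeOH, rt
Reagents that add atoms: chlorotrimethylsilane C[Si](C)(C)Cl
Why: Base-induced double elimination of a 2,3-epoxy chloride: deprotonation next to chlorine opens the epoxide to a chlorovinyl alkoxide, loss of HCl gives the alkyne, the third equivalent of base leaves the acetylide that is silylated in the same flask, and dilute acid cleaves only the labile O–Si bond; the tertiary C–O bond is never broken, so the S centre is carried over.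

Step 5
Reactants: 8 ethynylmagnesium bromide; 9 triisopropyl borate
Product: 11 diisopropyl ethynylboronate, via bromomagnesium ethynyltriisopropoxyborate 10 (not isolated)
Conditions: THF/Et2O, −78 °C; HCl (1.0 equiv, 2 M in Et2O), −78 °C to rt; filtration and distillation under argon
Reagents that add atoms: none
Why: Addition of the alkynyl Grignard reagent to the borate ester gives the ate complex, from which one equivalent of anhydrous acid removes a single isopropoxide (the standard ate-complex protonolysis route to alkynylboronic esters), and distillation with exclusion of moisture delivers the ester.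

Step 6
Reactants: 12 creosol (2-methoxy-4-methylphenol)
Product: 13 2-hydroxy-3-methoxy-5-methylbenzaldehyde
Conditions: MgCl2 (1.5 equiv), Et3N, (CH2O)n, MeCN, reflux; 1 M HCl work-up
Reagents that add atoms: paraformaldehyde, reacting as formaldehyde C=O
Why: Casnati–Skattebøl ortho-formylation: the magnesium phenoxide delivers formaldehyde to the only free ortho position (para is blocked by the methyl group), and a second formaldehyde oxidises the benzylic alkoxide to the aldehyde by hydride transfer.

Step 7
Reactants: 13 2-hydroxy-3-methoxy-5-methylbenzaldehyde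
Product: 14 2,3-dihydroxy-5-methylbenzaldehyde
Conditions: BBr3 (2.5 equiv), CH2Cl2, −78 °C to rt; H2O
Reagents that add atoms: none
Why: Lewis acid ether cleavage: BBr3 binds the methoxy oxygen and bromide removes the methyl group by SN2, as is routine for aldehydes of the ortho-vanillin type.

Step 8
Reactants: 14 2,3-dihydroxy-5-methylbenzaldehyde
Product: 15 2,3-bis(benzyloxy)-5-methylbenzaldehyde
Conditions: BnBr (2.5 equiv), K2CO3, DMF, 60 °C, argon
Reagents that add atoms: benzyl bromide BrCc1ccccc1
Why: Williamson ether synthesis on both phenoxides; benzyl withstands organometallics, ruthenium, basic peroxide and hot base and leaves at the end by neutral hydrogenolysis, the deprotection that the acid-sensitive tertiary benzylic alcohol tolerates best.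

Step 9
Reactants: 15 2,3-bis(benzyloxy)-5-methylbenzaldehyde
Product: 16 [2,3-bis(benzyloxy)-5-methylphenyl]methanol
Conditions: NaBH4, MeOH/THF, 0 °C
Reagents that add atoms: none
Why: Borohydride reduction of an aromatic aldehyde, with no other reducible group present.

Step 10
Reactants: 16 [2,3-bis(benzyloxy)-5-methylphenyl]methanol
Product: 17 1,2-bis(benzyloxy)-3-(bromomethyl)-5-methylbenzene
Conditions: PBr3 (0.4 equiv), Et2O, 0 °C; used without storage
Reagents that add atoms: phosphorus tribromide BrP(Br)Br
Why: Conversion of a primary benzylic alcohol into the bromide through its phosphite ester and SN2 attack of bromide; the low temperature and the absence of strong acid keep the benzyl ethers in place.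

Step 11
Reactants: 17 1,2-bis(benzyloxy)-3-(bromomethyl)-5-methylbenzene; 8 ethynylmagnesium bromide
Product: 18 1,2-bis(benzyloxy)-5-methyl-3-(prop-2-yn-1-yl)benzene
Conditions: 8 (3 equiv), CuBr (15 mol %), THF, 50 °C; aq NH4Cl
Reagents that add atoms: none
Why: Copper-catalysed sp–sp3 cross-coupling of an alkynyl Grignard reagent with a benzylic bromide; the excess of 8 keeps the product from being alkylated a second time, and the mild quench avoids propargyl to allene isomerisation.

Step 12
Reactants: 7 (S)-3,7-dimethyl-1-(trimethylsilyl)oct-1-yn-3-ol; 11 diisopropyl ethynylboronate; 18 1,2-bis(benzyloxy)-5-methyl-3-(prop-2-yn-1-yl)benzene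
Product: 20 (3S)-6-[2,3-bis(benzyloxy)-5-methylbenzyl]-1-isopropoxy-3-methyl-3-(4-methylpentyl)-4-(trimethylsilyl)-1,3-dihydro-2,1-benzoxaborole, via boron-bridged diyne 19 (not isolated)
Conditions: 7 (1.0 equiv), 11 (1.2 equiv), toluene, 40 °C, 2-propanol stripped under reduced pressure; residue in ClCH2CH2Cl added slowly to 18 (1.5 equiv), Cp*RuCl(cod) (10 mol %), ClCH2CH2Cl, rt to 60 °C, argon; concentrated and used crude
Reagents that add atoms: none
Why: Alcohol exchange at boron, driven by removal of 2-propanol, ties two alkynes into the 1,6-diyne 19, which displaces cod from Cp*RuCl and undergoes oxidative cyclization from divalent to tetravalent ruthenium to a bicyclic ruthenacyclopentadiene in which B4–B5 already exists; alkyne 18 then inserts and reductive elimination releases the arene, forming B6–B1 and B2–B3. The closest known reaction type is the Cp*RuCl-catalysed (2+2+2) cyclotrimerization of an alkynylboronate, a propargylic alcohol and a terminal alkyne across a transient B–O link, together with the meta-selective cycloaddition of 1,6-diynes that carry one terminal substituent. Ring B closes by metal-templated (2+2+2) assembly of three alkynes, and the five-membered oxaborole closes in the oxidative cyclization, when B4–B5 spans the three-atom B–O–C7 bridge. No stereocentre is created: C7 is quaternary, has no acidic hydrogen and keeps its C–O bond, so the S configuration from step 1 passes through unchanged. Two selectivities are needed, the ortho relation of boron and C7, which the bridge enforces, and the orientation of 18, which the SiMe3 group on ruthenacycle carbon B3 secures by sending the bulky CH2Ar end of 18 to the unhindered CH terminus B6, so that the benzyl group lands on B1, meta to silicon. Slow addition of 19 to an excess of 18, and the silyl cap itself, hold back self-trimerization of the diyne.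

Step 13
Reactants: 20 (3S)-6-[2,3-bis(benzyloxy)-5-methylbenzyl]-1-isopropoxy-3-methyl-3-(4-methylpentyl)-4-(trimethylsilyl)-1,3-dihydro-2,1-benzoxaborole
Product: 21 5-[2,3-bis(benzyloxy)-5-methylbenzyl]-2-[(2S)-2-hydroxy-6-methylheptan-2-yl]-3-(trimethylsilyl)phenol
Conditions: H2O2 (30 % aq), NaOH (2 M), THF, 0 °C to rt; Na2S2O3, then aq NH4Cl; chromatography (excess 18 recovered)
Reagents that add atoms: hydrogen peroxide OO
Why: Oxidation of an arylboronic ester with basic hydrogen peroxide: hydroperoxide adds to boron, the aryl group migrates from boron to oxygen, and hydrolysis of the borate frees the B5 phenol and the C7 hydroxyl, whose C–O bond is not involved, so C7 stays S.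

Step 14
Reactants: 21 5-[2,3-bis(benzyloxy)-5-methylbenzyl]-2-[(2S)-2-hydroxy-6-methylheptan-2-yl]-3-(trimethylsilyl)phenol
Product: 23 5-[2,3-bis(benzyloxy)-5-methylbenzyl]-2-[(2S)-2-hydroxy-6-methylheptan-2-yl]phenol, via tertiary trimethylsilyl ether 22 (not isolated)
Conditions: KOt-Bu (3 equiv), DMSO/H2O 19:1, argon, rt to 50 °C; aq NH4Cl
Reagents that add atoms: none
Why: Hydroxyl-assisted protodesilylation (1,4 carbon-to-oxygen silyl shift of the Brook type): the C7 alkoxide attacks the neighbouring silicon through a five-membered silicate, water protonates B3 as the B3–Si bond breaks with relief of the strain between SiMe3 and the quaternary C7, and hydroxide hydrolyses the silyl ether; doing this after the oxidation makes the free alkoxide available, keeps the C–B bond away from hot base, and no acid is present that could ionise the tertiary benzylic alcohol.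

Step 15
Reactants: 23 5-[2,3-bis(benzyloxy)-5-methylbenzyl]-2-[(2S)-2-hydroxy-6-methylheptan-2-yl]phenol
Product: 24 asperchondol A
Conditions: H2 (1 atm), Pd/C, EtOAc/EtOH, rt; filtration and concentration under argon
Reagents that add atoms: none
Why: Catalytic hydrogenolysis of the two aryl benzyl ethers under neutral conditions; the hindered tertiary benzylic C7–OH is cleaved only when acid assists, so it and its S configuration persist, and the oxidation-prone catechol appears only in the last flask.

Compound list
1 | geraniol | CC(C)=CCC/C(C)=C/CO | starting material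
2 | (2S,3S)-2,3-epoxygeraniol | OC[C@@H]1O[C@@]1(C)CCC=C(C)C | intermediate
3 | [(2S,3S)-3-methyl-3-(4-methylpentyl)oxiran-2-yl]methanol | OC[C@@H]1O[C@@]1(C)CCCC(C)C | intermediate
4 | (2S,3R)-3-(chloromethyl)-2-methyl-2-(4-methylpentyl)oxirane | ClC[C@@H]1O[C@@]1(C)CCCC(C)C | intermediate
5 | dilithium salt of (S)-3,7-dimethyloct-1-yn-3-ol (acetylide and alkoxide) | [Li]C#C[C@@](C)(O[Li])CCCC(C)C | intermediate
6 | (S)-3,7-dimethyl-1-(trimethylsilyl)-3-(trimethylsilyloxy)oct-1-yne | C[Si](C)(C)C#C[C@@](C)(O[Si](C)(C)C)CCCC(C)C | intermediate
7 | (S)-3,7-dimethyl-1-(trimethylsilyl)oct-1-yn-3-ol | C[Si](C)(C)C#C[C@@](C)(O)CCCC(C)C | intermediate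
8 | ethynylmagnesium bromide | C#C[Mg]Br | starting material
9 | triisopropyl borate | CC(C)OB(OC(C)C)OC(C)C | starting material
10 | bromomagnesium ethynyltriisopropoxyborate | C#C[B-](OC(C)C)(OC(C)C)OC(C)C.[Mg+]Br | intermediate
11 | diisopropyl ethynylboronate | C#CB(OC(C)C)OC(C)C | intermediate
12 | creosol (2-methoxy-4-methylphenol) | COc1cc(C)ccc1O | starting material
13 | 2-hydroxy-3-methoxy-5-methylbenzaldehyde | COc1cc(C)cc(C=O)c1O | intermediate
14 | 2,3-dihydroxy-5-methylbenzaldehyde | Cc1cc(O)c(O)c(C=O)c1 | intermediate
15 | 2,3-bis(benzyloxy)-5-methylbenzaldehyde | Cc1cc(OCc2ccccc2)c(OCc2ccccc2)c(C=O)c1 | intermediate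
16 | [2,3-bis(benzyloxy)-5-methylphenyl]methanol | Cc1cc(OCc2ccccc2)c(OCc2ccccc2)c(CO)c1 | intermediate
17 | 1,2-bis(benzyloxy)-3-(bromomethyl)-5-methylbenzene | Cc1cc(OCc2ccccc2)c(OCc2ccccc2)c(CBr)c1 | intermediate
18 | 1,2-bis(benzyloxy)-5-methyl-3-(prop-2-yn-1-yl)benzene | C#CCc1cc(C)cc(OCc2ccccc2)c1OCc1ccccc1 | intermediate
19 | isopropyl (S)-3,7-dimethyl-1-(trimethylsilyl)oct-1-yn-3-yl ethynylboronate (boron-bridged 1,6-diyne) | C#CB(OC(C)C)O[C@](C)(C#C[Si](C)(C)C)CCCC(C)C | intermediate
20 | (3S)-6-[2,3-bis(benzyloxy)-5-methylbenzyl]-1-isopropoxy-3-methyl-3-(4-methylpentyl)-4-(trimethylsilyl)-1,3-dihydro-2,1-benzoxaborole | CC(C)CCC[C@]1(C)OB(OC(C)C)c2cc(Cc3cc(C)cc(OCc4ccccc4)c3OCc3ccccc3)cc([Si](C)(C)C)c21 | intermediate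
21 | 5-[2,3-bis(benzyloxy)-5-methylbenzyl]-2-[(2S)-2-hydroxy-6-methylheptan-2-yl]-3-(trimethylsilyl)phenol | Cc1cc(OCc2ccccc2)c(OCc2ccccc2)c(Cc2cc([Si](C)(C)C)c([C@@](C)(O)CCCC(C)C)c(O)c2)c1 | intermediate
22 | 5-[2,3-bis(benzyloxy)-5-methylbenzyl]-2-[(2S)-6-methyl-2-(trimethylsilyloxy)heptan-2-yl]phenol | Cc1cc(OCc2ccccc2)c(OCc2ccccc2)c(Cc2ccc([C@@](C)(O[Si](C)(C)C)CCCC(C)C)c(O)c2)c1 | intermediate
23 | 5-[2,3-bis(benzyloxy)-5-methylbenzyl]-2-[(2S)-2-hydroxy-6-methylheptan-2-yl]phenol | Cc1cc(OCc2ccccc2)c(OCc2ccccc2)c(Cc2ccc([C@@](C)(O)CCCC(C)C)c(O)c2)c1 | intermediate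
24 | asperchondol A, 3-{3-hydroxy-4-[(2S)-2-hydroxy-6-methylheptan-2-yl]benzyl}-5-methylbenzene-1,2-diol | Cc1cc(O)c(O)c(Cc2ccc([C@@](C)(O)CCCC(C)C)c(O)c2)c1 | target

Total step count: 15.

Longest linear sequence: 10 steps, from creosol 12 through steps 6 to 15. The geraniol branch reaches the target in 8 steps and the boronate branch in 5.

Steps most likely to fail

First, step 12.
- Esterification of the hindered tertiary alcohol at boron may stay incomplete or revert, so that free alkynes trimerize without order.
- Oxidative cyclization at the silyl-capped alkyne may be slow enough for self-trimerization of 18 to take over.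
- The orientation of 18 during insertion may be less than clean.

The fallback replaces the reversible boron bridge by an irreversible, isolable silicon bridge and sets out from 7, 8 and 18. Me2SiCl2 (excess) and 8 give, after distillation, chloro(ethynyl)dimethylsilane F1. This silylates 7 (imidazole, DMF, rt) to the silicon-bridged diyne F2, which can be chromatographed and characterised before any catalyst is spent. Silicon-tethered (2+2+2) cycloaddition of F2 and 18 should give the benzoxasilole F3 with the same set of new bonds. It can be run with Cp*RuCl(cod), or with RhCl(PPh3)3 or CpCo(CO)2 at higher temperature, which the Si–O bridge tolerates. Tamao–Fleming oxidation (H2O2, KF, KHCO3, THF/MeOH) then converts the B5–Si bond into the phenol and frees the C7 hydroxyl. The route is rejoined at 21.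

Second, step 14. Attack at the crowded silicon may be slow. Prolonged heating of the phenoxide in strong base may then start loss of the C7 hydroxyl through an ortho-quinone methide, ending in dehydration or in racemisation by re-addition of hydroxide. The fallback takes silicon off before either oxygen is unmasked and sets out from 20. Base-catalysed protodesilylation (KOSiMe3, wet DMSO, 60 °C) is run on the boron heterocycle, where no phenoxide exists and the C7 oxygen is held in the ring. It should give the silicon-free hydroxybenzoxaborole F4. Oxidation as in step 13 then leads directly to 23, where the route is rejoined. The price is exposure of the C–B bond to hot base, with possible protodeboronation, which is why this order is the second choice.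

Third, step 11.
- The product acetylide may be alkylated a second time.
- The electron-rich benzylic bromide may homocouple.
- Basic magnesium species may shift the triple bond towards the allene.

The fallback builds the alkyne from a carbonyl group instead of displacing a halide and sets out from 15. Wittig methoxymethylenation (Ph3P=CHOMe from (methoxymethyl)triphenylphosphonium chloride and KOt-Bu, THF, 0 °C) gives the aryl enol ether F5 as an E/Z mixture. Mild acid hydrolysis (1 M HCl, THF, rt) gives the arylacetaldehyde F6. Seyferth–Gilbert homologation with the Ohira–Bestmann reagent (K2CO3, MeOH, 0 °C to rt) then gives 18, where the route is rejoined. Steps 9 to 11 are replaced by three operations, so the count does not change.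

Further compounds
F1 | step 12 | chloro(ethynyl)dimethylsilane | C#C[Si](C)(C)Cl
F2 | step 12 | (S)-{[3,7-dimethyl-1-(trimethylsilyl)oct-1-yn-3-yl]oxy}(ethynyl)dimethylsilane | C#C[Si](C)(C)O[C@](C)(C#C[Si](C)(C)C)CCCC(C)C
F3 | step 12 | (3S)-6-[2,3-bis(benzyloxy)-5-methylbenzyl]-1,1,3-trimethyl-3-(4-methylpentyl)-4-(trimethylsilyl)-1,3-dihydro-2,1-benzoxasilole | CC(C)CCC[C@]1(C)O[Si](C)(C)c2cc(Cc3cc(C)cc(OCc4ccccc4)c3OCc3ccccc3)cc([Si](C)(C)C)c21
F4 | step 14 | (3S)-6-[2,3-bis(benzyloxy)-5-methylbenzyl]-3-methyl-3-(4-methylpentyl)-2,1-benzoxaborol-1(3H)-ol | CC(C)CCC[C@]1(C)OB(O)c2cc(Cc3cc(C)cc(OCc4ccccc4)c3OCc3ccccc3)ccc21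
F5 | step 11 | 1,2-bis(benzyloxy)-3-(2-methoxyethenyl)-5-methylbenzene (E/Z mixture) | COC=Cc1cc(C)cc(OCc2ccccc2)c1OCc1ccccc1
F6 | step 11 | 2-[2,3-bis(benzyloxy)-5-methylphenyl]acetaldehyde | O=CCc1cc(C)cc(OCc2ccccc2)c1OCc1ccccc1
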